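Target locants: indane C1 (aroyl group, carbonyl carbon C8), C2 (4-hydroxyphenyl), C3 (3,5-dihydroxyphenyl); ring A is C3a–C7a with oxygen on C4 and C6. C7a is meta to both ring A oxygens, so no electrophilic ring closure can reach it. Its neighbour C1 carries a carbonyl carbon outside the ring, and this C7a–C1–C8(=O) array is what is left when an aryl carbon shifts from a ketone carbon to an adjacent diazo carbon.
Cuts, in retrosynthetic order: C8–aryl (aryl Grignard reagent plus ketene C1=C8=O); C1–C7a (retro-Wolff, C8 goes back between C7a and C1, five-membered ring becomes a 2-diazo-1-tetralone); C3–aryl (Suzuki coupling); C3–C3a (Friedel–Crafts acylation at the ring A carbon ortho/para to oxygen); C1–C2 (enolate alkylation).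
Forward: the C7a–C8 bond comes ready-made in 3,5-bis(benzyloxy)acetophenone. Then follow chain assembly, closure of the six-membered ring, arylation to a cyclic stilbene, hydrogenation, diazo transfer, contraction of the six- to the five-membered ring, aryl addition to the ketene and debenzylation.
Stereochemistry: a CBS reduction sets one carbinol centre at the future C8. Its bulky silyl ether sends H2 to the opposite face of the stilbene (syn addition, cis C2/C3 in the absolute sense) and is then oxidised away. The labile C1 is made last by kinetic protonation of the enolate on the face away from both aryl groups.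
Key step: step 14

Assumption: in the given SMILES H1, H2 and H3 lie on one face of the indane (all-cis, 1R,2R,3R). C1 is therefore the less stable epimer and is kept away from acid and base once it is set.

Step 1
Reactants: 1 3,5-bis(benzyloxy)acetophenone
Product: 2 2-bromo-1-[3,5-bis(benzyloxy)phenyl]ethan-1-one
Conditions: CuBr2 (2.1 equiv), EtOAc/CHCl3, reflux
Reagents that add atoms: copper dibromide, Br[Cu]Br
Why: Heterogeneous α-bromination of an aryl methyl ketone with CuBr2 delivers bromine to the enol carbon without building up free Br2, so the activated resorcinol ring and the benzyl ethers should be left alone.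

Step 2
Reactants: 3 methyl 2-[4-(benzyloxy)phenyl]acetate; 2 2-bromo-1-[3,5-bis(benzyloxy)phenyl]ethan-1-one
Product: 5 methyl 2-[4-(benzyloxy)phenyl]-4-[3,5-bis(benzyloxy)phenyl]-4-oxobutanoate (racemic), via lithium enolate 4 (not isolated)
Conditions: LiN(SiMe3)2, THF, −78 °C; then 2, −78 → −20 °C
Reagents that add atoms: lithium hexamethyldisilazide, [Li]N([Si](C)(C)C)[Si](C)(C)C (supplies the lithium of 4; no atom of it stays in 5)
Why: SN2 alkylation of a preformed ester enolate with a phenacyl bromide, a very reactive primary electrophile, forms the C1–C2 bond of the target, and the new centre may be racemic because step 7 flattens it again.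

Step 3
Reactants: 5 methyl 2-[4-(benzyloxy)phenyl]-4-[3,5-bis(benzyloxy)phenyl]-4-oxobutanoate
Product: 6 methyl (4R)-2-[4-(benzyloxy)phenyl]-4-[3,5-bis(benzyloxy)phenyl]-4-hydroxybutanoate (both C2 epimers)
Conditions: (S)-Me-CBS [(S)-1-methyl-3,3-diphenyltetrahydro-1H,3H-pyrrolo[1,2-c][1,3,2]oxazaborole, 15 mol %], BH3·SMe2, THF, −20 °C; MeOH quench
Reagents that add atoms: none
Why: In the Corey–Bakshi–Shibata reduction the (S)-oxazaborolidine holds borane and ketone so that the large aryl group points away from the catalyst, which for aryl/CH2R ketones gives the (R)-carbinol whatever the remote C2 centre, and the non-basic medium spares the ester and leaves the γ-hydroxy ester open.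

Step 4
Reactants: 6 methyl (4R)-2-[4-(benzyloxy)phenyl]-4-[3,5-bis(benzyloxy)phenyl]-4-hydroxybutanoate
Product: 7 methyl (4R)-2-[4-(benzyloxy)phenyl]-4-[3,5-bis(benzyloxy)phenyl]-4-[(triisopropylsilyl)oxy]butanoate (both C2 epimers)
Conditions: iPr3SiOTf, 2,6-lutidine, CH2Cl2, −40 → 0 °C (crude 6 used at once)
Reagents that add atoms: triisopropylsilyl trifluoromethanesulfonate, CC(C)[Si](OS(=O)(=O)C(F)(F)F)(C(C)C)C(C)C
Why: O-silylation with a silyl triflate and a hindered pyridine is fast enough in the cold to outrun lactonisation, and the triisopropylsilyl group is chosen because it withstands the acid of step 6, makes its oxygen too hindered to attack an acyl chloride and later screens one face of the ring.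

Step 5
Reactants: 7 methyl (4R)-2-[4-(benzyloxy)phenyl]-4-[3,5-bis(benzyloxy)phenyl]-4-[(triisopropylsilyl)oxy]butanoate
Product: 8 (4R)-2-[4-(benzyloxy)phenyl]-4-[3,5-bis(benzyloxy)phenyl]-4-[(triisopropylsilyl)oxy]butanoic acid (both C2 epimers)
Conditions: LiOH, THF/MeOH/H2O, rt; then 1 M HCl to pH 3, 0 °C
Reagents that add atoms: lithium hydroxide, [Li+].[OH-]
Why: Ordinary saponification of a methyl ester, to which the silyl and benzyl ethers are inert and in which epimerisation at C2 does not matter.

Step 6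
Reactants: 8 (4R)-2-[4-(benzyloxy)phenyl]-4-[3,5-bis(benzyloxy)phenyl]-4-[(triisopropylsilyl)oxy]butanoic acid
Product: 10 (4R)-6,8-bis(benzyloxy)-2-[4-(benzyloxy)phenyl]-4-[(triisopropylsilyl)oxy]-3,4-dihydronaphthalen-1(2H)-one (both C2 epimers), via acid chloride 9 (not isolated)
Conditions: (COCl)2, DMF (cat.), CH2Cl2, 0 °C → rt, evaporate; then (CF3)2CHOH, rt
Reagents that add atoms: oxalyl chloride, O=C(Cl)C(=O)Cl (supplies the chlorine of 9; no atom of it stays in 10)
Why: Intramolecular Friedel–Crafts acylation closes the six-membered ring at the ring A carbon ortho to one and para to the other benzyloxy group (the two candidate positions are equivalent), and activating the acid chloride only by hydrogen bonding to hexafluoropropan-2-ol, a metal-free variant suited to electron-rich arenes, avoids the Lewis acids that would strip the benzyl ether peri to the new ketone.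

Step 7
Reactants: 10 (4R)-6,8-bis(benzyloxy)-2-[4-(benzyloxy)phenyl]-4-[(triisopropylsilyl)oxy]-3,4-dihydronaphthalen-1(2H)-one
Product: 12 (4R)-6,8-bis(benzyloxy)-2-[4-(benzyloxy)phenyl]-4-[(triisopropylsilyl)oxy]-3,4-dihydronaphthalen-1-yl trifluoromethanesulfonate, via potassium enolate 11 (not isolated)
Conditions: KN(SiMe3)2 (1.05 equiv), THF, −78 °C; then PhNTf2, −78 °C → rt
Reagents that add atoms: potassium hexamethyldisilazide, [K]N([Si](C)(C)C)[Si](C)(C)C (supplies the potassium of 11 only); N-phenylbis(trifluoromethanesulfonimide), O=S(=O)(N(c1ccccc1)S(=O)(=O)C(F)(F)F)C(F)(F)F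
Why: Enol triflate formation exploits the high acidity of C2–H in a 2-aryl-1-tetralone, the property that would defeat addition of an aryl metal to this hindered electron-rich carbonyl group, and gives a single regiodefined enolate that is sulfonylated on oxygen with erasure of the C2 centre.

Step 8
Reactants: 13 1-bromo-3,5-bis(benzyloxy)benzene
Product: 14 2-[3,5-bis(benzyloxy)phenyl]-4,4,5,5-tetramethyl-1,3,2-dioxaborolane
Conditions: bis(pinacolato)diboron, PdCl2(dppf) (3 mol %), KOAc, 1,4-dioxane, 90 °C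
Reagents that add atoms: bis(pinacolato)diboron, CC1(C)OB(OC1(C)C)B1OC(C)(C)C(C)(C)O1
Why: Miyaura borylation of an unhindered aryl bromide tolerates benzyl ethers.

Step 9
Reactants: 12 (4R)-6,8-bis(benzyloxy)-2-[4-(benzyloxy)phenyl]-4-[(triisopropylsilyl)oxy]-3,4-dihydronaphthalen-1-yl trifluoromethanesulfonate; 14 2-[3,5-bis(benzyloxy)phenyl]-4,4,5,5-tetramethyl-1,3,2-dioxaborolane
Product: 15 (1R)-5,7-bis(benzyloxy)-3-[4-(benzyloxy)phenyl]-4-[3,5-bis(benzyloxy)phenyl]-1-[(triisopropylsilyl)oxy]-1,2-dihydronaphthalene (numbered from the silyloxy carbon from here on)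
Conditions: Pd(OAc)2 (5 mol %), SPhos (2-dicyclohexylphosphino-2',6'-dimethoxybiphenyl, 10 mol %), K3PO4, THF/H2O, 60 °C
Reagents that add atoms: none
Why: Suzuki–Miyaura coupling of an enol triflate with a boronate that has no ortho substituents, run with a bulky biarylphosphine made for crowded partners, forms the C3–aryl bond of the target in a weakly basic medium that, unlike acid dehydration of a tertiary carbinol, gives no opening for loss of silanol and aromatisation.

Step 10
Reactants: 15 (1R)-5,7-bis(benzyloxy)-3-[4-(benzyloxy)phenyl]-4-[3,5-bis(benzyloxy)phenyl]-1-[(triisopropylsilyl)oxy]-1,2-dihydronaphthalene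
Product: 16 (1R,3S,4R)-5,7-bis(benzyloxy)-3-[4-(benzyloxy)phenyl]-4-[3,5-bis(benzyloxy)phenyl]-1-[(triisopropylsilyl)oxy]-1,2,3,4-tetrahydronaphthalene (silyloxy group and both aryl groups on one face)
Conditions: H2 (50 bar), [Ir(cod)(PCy3)(py)][B(C6H3-3,5-(CF3)2)4] (5 mol %), CH2Cl2, rt
Reagents that add atoms: none
Why: Homogeneous hydrogenation with the cation [Ir(cod)(PCy3)(py)]+, a catalyst type that reduces tetrasubstituted alkenes and leaves benzyl ethers intact, adds both hydrogens to one face (syn addition, hence cis C3/C4), and that face should be the one opposite the silyloxy group, which sits pseudoaxial to avoid the peri hydrogen on C8 and covers alkene carbon C3, so the (1R) centre dictates (3S,4R).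

Step 11
Reactants: 16 (1R,3S,4R)-5,7-bis(benzyloxy)-3-[4-(benzyloxy)phenyl]-4-[3,5-bis(benzyloxy)phenyl]-1-[(triisopropylsilyl)oxy]-1,2,3,4-tetrahydronaphthalene
Product: 17 (1R,3S,4R)-5,7-bis(benzyloxy)-3-[4-(benzyloxy)phenyl]-4-[3,5-bis(benzyloxy)phenyl]-1,2,3,4-tetrahydronaphthalen-1-ol
Conditions: Bu4NF, THF, rt
Reagents that add atoms: none
Why: Fluoride-induced silyl ether cleavage is driven by the Si–F bond and nothing else in the molecule responds to fluoride.

Step 12
Reactants: 17 (1R,3S,4R)-5,7-bis(benzyloxy)-3-[4-(benzyloxy)phenyl]-4-[3,5-bis(benzyloxy)phenyl]-1,2,3,4-tetrahydronaphthalen-1-ol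
Product: 18 (3S,4R)-5,7-bis(benzyloxy)-3-[4-(benzyloxy)phenyl]-4-[3,5-bis(benzyloxy)phenyl]-3,4-dihydronaphthalen-1(2H)-one (cis)
Conditions: Dess–Martin periodinane, CH2Cl2, 0 °C → rt
Reagents that add atoms: none
Why: Dess–Martin oxidation of a secondary benzylic alcohol under nearly neutral conditions removes the control centre that is no longer needed, while C3 and C4, being β and γ to the new carbonyl group, cannot epimerise through the enol.

Step 13
Reactants: 18 (3S,4R)-5,7-bis(benzyloxy)-3-[4-(benzyloxy)phenyl]-4-[3,5-bis(benzyloxy)phenyl]-3,4-dihydronaphthalen-1(2H)-one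
Product: 21 (3S,4R)-5,7-bis(benzyloxy)-3-[4-(benzyloxy)phenyl]-4-[3,5-bis(benzyloxy)phenyl]-2-diazo-3,4-dihydronaphthalen-1(2H)-one (cis), via lithium enolate 19 (not isolated), via trifluoroacetyl ketone 20 (not isolated)
Conditions: LiN(SiMe3)2, THF, −78 °C; CF3CO2CH2CF3; aq HCl wash, concentrate; then 4-AcNHC6H4SO2N3, Et3N, H2O (1 equiv), MeCN, rt, dark
Reagents that add atoms: lithium hexamethyldisilazide, [Li]N([Si](C)(C)C)[Si](C)(C)C (lithium of 19 only); 2,2,2-trifluoroethyl trifluoroacetate, O=C(OCC(F)(F)F)C(F)(F)F (trifluoroacetyl group of 20 only); 4-acetamidobenzenesulfonyl azide, CC(=O)Nc1ccc(cc1)S(=O)(=O)N=[N+]=[N-] (the two nitrogen atoms of 21)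
Why: In this detrifluoroacetylative variant of the Regitz diazo transfer the enolate, which can form only at C2, is trifluoroacetylated and the resulting 1,3-dicarbonyl compound takes N2 from the sulfonyl azide with loss of the activating group as its sulfonamide, a sequence made for simple ketones such as 1-tetralones that do not react with sulfonyl azides directly.

Step 14
Reactants: 21 (3S,4R)-5,7-bis(benzyloxy)-3-[4-(benzyloxy)phenyl]-4-[3,5-bis(benzyloxy)phenyl]-2-diazo-3,4-dihydronaphthalen-1(2H)-one
Product: 22 [(2S,3R)-4,6-bis(benzyloxy)-2-[4-(benzyloxy)phenyl]-3-[3,5-bis(benzyloxy)phenyl]-2,3-dihydro-1H-inden-1-ylidene]methanone (cis-2,3-diarylindan-1-ylidene ketene; kept as the cold solution)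
Conditions: hν (365 nm LED), dry degassed toluene (0.01 M), −78 °C, Ar; followed by IR (diazo band against ketene band)
Reagents that add atoms: none
Why: Light absorbed by the diazoketone expels N2 while the C1–C8a σ bond, held antiperiplanar to the C2–N bond because the six-membered ring locks C=O and C=N2 s-cis, shifts from the carbonyl carbon to C2, so that ring A carbon C8a (C7a of the target) becomes bonded to the former diazo carbon (C1 of the target) and the old carbonyl carbon is left outside the ring as ketene carbon C8. The closest known reaction is the photochemical Wolff rearrangement of cyclic 2-diazo-1-ketones, by which 2-diazo-1-tetralones are contracted to indane-1-carboxylic acid derivatives, run here without a protic trap so that the ketene itself is the product. The five-membered ring is closed by this 1,2-aryl shift (a contraction of the six-membered ring, not an end-to-end cyclisation), and since the aryl carbon is the only substituent on the carbonyl carbon that can migrate, only one ring can form. No stereocentre is created: C3 and C4 of 21 take no part and reappear unchanged as C2 and C3 of 22, while C1 becomes sp2 and is left to step 16. The selectivity needed is aryl shift over 1,2-shift of the benzylic C3–H or of the C3 aryl group to a free carbene, and it is secured by the locked s-cis geometry, by direct unsensitised irradiation and by the low temperature, all of which favour loss of N2 in concert with migration. At 365 nm only the diazoketone absorbs appreciably, the benzyl ethers being transparent, and dilute dry toluene at −78 °C should keep the hindered aryl(alkyl)ketene from hydration, dimerisation and secondary photolysis until it is used.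

Step 15
Reactants: 23 1-(benzyloxy)-4-bromobenzene
Product: 24 4-(benzyloxy)phenylmagnesium bromide (titrated THF solution, prepared beforehand)
Conditions: Mg turnings, iodine crystal, THF, reflux
Reagents that add atoms: magnesium, [Mg]
Why: Grignard reagent formation by insertion of magnesium into an aryl bromide leaves the benzyl ether untouched.

Step 16
Reactants: 22 [(2S,3R)-4,6-bis(benzyloxy)-2-[4-(benzyloxy)phenyl]-3-[3,5-bis(benzyloxy)phenyl]-2,3-dihydro-1H-inden-1-ylidene]methanone; 24 4-(benzyloxy)phenylmagnesium bromide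
Product: 26 [(1R,2R,3R)-4,6-bis(benzyloxy)-2-[4-(benzyloxy)phenyl]-3-[3,5-bis(benzyloxy)phenyl]-2,3-dihydro-1H-inden-1-yl][4-(benzyloxy)phenyl]methanone (all-cis), via bromomagnesium enolate 25 (not isolated)
Conditions: 24 (1.1 equiv, THF) added to 22 in toluene, −78 °C; then AcOH in THF, −78 °C; pH 7 phosphate buffer; short column on deactivated silica
Reagents that add atoms: none
Why: Addition of an organomagnesium reagent to the sp carbon of a ketene gives the enolate and stops there because no carbonyl group exists until the quench, and kinetic protonation then reaches planar C1 from the face away from the cis C2 and C3 aryl groups (allylic strain with the exocyclic enolate pushes the C2 aryl group pseudoaxial), which turns the aroyl group to the crowded face and sets (1R), while acetic acid at −78 °C leaves only non-basic acetate behind so the labile centre is not equilibrated (C2 is now called R only because C1 loses CIP rank).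

Step 17
Reactants: 26 hexa-O-benzyl derivative of the target
Product: 27 [(1R,2R,3R)-3-(3,5-dihydroxyphenyl)-4,6-dihydroxy-2-(4-hydroxyphenyl)-2,3-dihydro-1H-inden-1-yl](4-hydroxyphenyl)methanone
Conditions: H2 (1 atm), 10% Pd/C, THF/MeOH, rt, stopped at full debenzylation
Reagents that add atoms: none
Why: Catalytic hydrogenolysis of the six aryl benzyl ethers over Pd/C runs in a neutral medium without acid or base that could enolise the ketone, so C1 is kept, and the electron-rich 4-oxygenated aryl ketone is reduced far more slowly than benzyl ethers are cleaved.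

Compound list
1 | 3,5-bis(benzyloxy)acetophenone | CC(=O)c1cc(OCc2ccccc2)cc(OCc2ccccc2)c1 | starting material
2 | 2-bromo-1-[3,5-bis(benzyloxy)phenyl]ethan-1-one | O=C(CBr)c1cc(OCc2ccccc2)cc(OCc2ccccc2)c1 | intermediate
3 | methyl 2-[4-(benzyloxy)phenyl]acetate | COC(=O)Cc1ccc(OCc2ccccc2)cc1 | starting material
4 | lithium enolate of 3 | [Li]OC(OC)=Cc1ccc(OCc2ccccc2)cc1 | intermediate
5 | methyl 2-[4-(benzyloxy)phenyl]-4-[3,5-bis(benzyloxy)phenyl]-4-oxobutanoate (racemic) | COC(=O)C(CC(=O)c1cc(OCc2ccccc2)cc(OCc2ccccc2)c1)c1ccc(OCc2ccccc2)cc1 | intermediate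
6 | methyl (4R)-2-[4-(benzyloxy)phenyl]-4-[3,5-bis(benzyloxy)phenyl]-4-hydroxybutanoate (both C2 epimers) | COC(=O)C(C[C@@H](O)c1cc(OCc2ccccc2)cc(OCc2ccccc2)c1)c1ccc(OCc2ccccc2)cc1 | intermediate
7 | methyl (4R)-2-[4-(benzyloxy)phenyl]-4-[3,5-bis(benzyloxy)phenyl]-4-[(triisopropylsilyl)oxy]butanoate (both C2 epimers) | COC(=O)C(C[C@@H](O[Si](C(C)C)(C(C)C)C(C)C)c1cc(OCc2ccccc2)cc(OCc2ccccc2)c1)c1ccc(OCc2ccccc2)cc1 | intermediate
8 | (4R)-2-[4-(benzyloxy)phenyl]-4-[3,5-bis(benzyloxy)phenyl]-4-[(triisopropylsilyl)oxy]butanoic acid (both C2 epimers) | OC(=O)C(C[C@@H](O[Si](C(C)C)(C(C)C)C(C)C)c1cc(OCc2ccccc2)cc(OCc2ccccc2)c1)c1ccc(OCc2ccccc2)cc1 | intermediate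
9 | acid chloride of 8 | ClC(=O)C(C[C@@H](O[Si](C(C)C)(C(C)C)C(C)C)c1cc(OCc2ccccc2)cc(OCc2ccccc2)c1)c1ccc(OCc2ccccc2)cc1 | intermediate
10 | (4R)-6,8-bis(benzyloxy)-2-[4-(benzyloxy)phenyl]-4-[(triisopropylsilyl)oxy]-3,4-dihydronaphthalen-1(2H)-one (both C2 epimers) | O=C1C(c2ccc(OCc3ccccc3)cc2)C[C@@H](O[Si](C(C)C)(C(C)C)C(C)C)c2cc(OCc3ccccc3)cc(OCc3ccccc3)c12 | intermediate
11 | potassium enolate of 10 | [K]OC1=C(c2ccc(OCc3ccccc3)cc2)C[C@@H](O[Si](C(C)C)(C(C)C)C(C)C)c2cc(OCc3ccccc3)cc(OCc3ccccc3)c12 | intermediate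
12 | (4R)-6,8-bis(benzyloxy)-2-[4-(benzyloxy)phenyl]-4-[(triisopropylsilyl)oxy]-3,4-dihydronaphthalen-1-yl trifluoromethanesulfonate | FC(F)(F)S(=O)(=O)OC1=C(c2ccc(OCc3ccccc3)cc2)C[C@@H](O[Si](C(C)C)(C(C)C)C(C)C)c2cc(OCc3ccccc3)cc(OCc3ccccc3)c12 | intermediate
13 | 1-bromo-3,5-bis(benzyloxy)benzene | Brc1cc(OCc2ccccc2)cc(OCc2ccccc2)c1 | starting material
14 | 2-[3,5-bis(benzyloxy)phenyl]-4,4,5,5-tetramethyl-1,3,2-dioxaborolane | CC1(C)OB(OC1(C)C)c1cc(OCc2ccccc2)cc(OCc2ccccc2)c1 | intermediate
15 | (1R)-5,7-bis(benzyloxy)-3-[4-(benzyloxy)phenyl]-4-[3,5-bis(benzyloxy)phenyl]-1-[(triisopropylsilyl)oxy]-1,2-dihydronaphthalene | C1(c2cc(OCc3ccccc3)cc(OCc3ccccc3)c2)=C(c2ccc(OCc3ccccc3)cc2)C[C@@H](O[Si](C(C)C)(C(C)C)C(C)C)c2cc(OCc3ccccc3)cc(OCc3ccccc3)c12 | intermediate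
16 | (1R,3S,4R)-5,7-bis(benzyloxy)-3-[4-(benzyloxy)phenyl]-4-[3,5-bis(benzyloxy)phenyl]-1-[(triisopropylsilyl)oxy]-1,2,3,4-tetrahydronaphthalene (all-cis) | CC(C)[Si](C(C)C)(C(C)C)O[C@H]1c2cc(OCc3ccccc3)cc(OCc3ccccc3)c2[C@@H](c2cc(OCc3ccccc3)cc(OCc3ccccc3)c2)[C@@H](c2ccc(OCc3ccccc3)cc2)C1 | intermediate
17 | (1R,3S,4R)-5,7-bis(benzyloxy)-3-[4-(benzyloxy)phenyl]-4-[3,5-bis(benzyloxy)phenyl]-1,2,3,4-tetrahydronaphthalen-1-ol | O[C@H]1c2cc(OCc3ccccc3)cc(OCc3ccccc3)c2[C@@H](c2cc(OCc3ccccc3)cc(OCc3ccccc3)c2)[C@@H](c2ccc(OCc3ccccc3)cc2)C1 | intermediate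
18 | (3S,4R)-5,7-bis(benzyloxy)-3-[4-(benzyloxy)phenyl]-4-[3,5-bis(benzyloxy)phenyl]-3,4-dihydronaphthalen-1(2H)-one (cis) | O=C1c2cc(OCc3ccccc3)cc(OCc3ccccc3)c2[C@@H](c2cc(OCc3ccccc3)cc(OCc3ccccc3)c2)[C@@H](c2ccc(OCc3ccccc3)cc2)C1 | intermediate
19 | lithium enolate of 18 | [Li]OC=1c2cc(OCc3ccccc3)cc(OCc3ccccc3)c2[C@@H](c2cc(OCc3ccccc3)cc(OCc3ccccc3)c2)[C@@H](c2ccc(OCc3ccccc3)cc2)C=1 | intermediate
20 | 2-(trifluoroacetyl) derivative of 18 (C2 undefined, largely enolised) | O=C1c2cc(OCc3ccccc3)cc(OCc3ccccc3)c2[C@@H](c2cc(OCc3ccccc3)cc(OCc3ccccc3)c2)[C@@H](c2ccc(OCc3ccccc3)cc2)C1C(=O)C(F)(F)F | intermediate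
21 | (3S,4R)-5,7-bis(benzyloxy)-3-[4-(benzyloxy)phenyl]-4-[3,5-bis(benzyloxy)phenyl]-2-diazo-3,4-dihydronaphthalen-1(2H)-one (cis) | O=C1c2cc(OCc3ccccc3)cc(OCc3ccccc3)c2[C@@H](c2cc(OCc3ccccc3)cc(OCc3ccccc3)c2)[C@@H](c2ccc(OCc3ccccc3)cc2)C1=[N+]=[N-] | intermediate
22 | [(2S,3R)-4,6-bis(benzyloxy)-2-[4-(benzyloxy)phenyl]-3-[3,5-bis(benzyloxy)phenyl]-2,3-dihydro-1H-inden-1-ylidene]methanone (ketene) | O=C=C1c2cc(OCc3ccccc3)cc(OCc3ccccc3)c2[C@@H](c2cc(OCc3ccccc3)cc(OCc3ccccc3)c2)[C@H]1c1ccc(OCc2ccccc2)cc1 | intermediate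
23 | 1-(benzyloxy)-4-bromobenzene | Brc1ccc(OCc2ccccc2)cc1 | starting material
24 | 4-(benzyloxy)phenylmagnesium bromide | Br[Mg]c1ccc(OCc2ccccc2)cc1 | intermediate
25 | bromomagnesium enolate of 26 (double bond geometry not assigned) | Br[Mg]OC(c1ccc(OCc2ccccc2)cc1)=C1c2cc(OCc3ccccc3)cc(OCc3ccccc3)c2[C@@H](c2cc(OCc3ccccc3)cc(OCc3ccccc3)c2)[C@H]1c1ccc(OCc2ccccc2)cc1 | intermediate
26 | hexa-O-benzyl derivative of the target, (1R,2R,3R), all-cis | O=C(c1ccc(OCc2ccccc2)cc1)[C@H]1c2cc(OCc3ccccc3)cc(OCc3ccccc3)c2[C@@H](c2cc(OCc3ccccc3)cc(OCc3ccccc3)c2)[C@H]1c1ccc(OCc2ccccc2)cc1 | intermediate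
27 | [(1R,2R,3R)-3-(3,5-dihydroxyphenyl)-4,6-dihydroxy-2-(4-hydroxyphenyl)-2,3-dihydro-1H-inden-1-yl](4-hydroxyphenyl)methanone | O=C(c1ccc(O)cc1)[C@H]1c2cc(O)cc(O)c2[C@@H](c2cc(O)cc(O)c2)[C@H]1c1ccc(O)cc1 | target

Total step count: 17. Longest linear sequence: 15 steps from 1 (steps 1–7, 9–14, 16 and 17). Steps 8 and 15 are side branches.

Steps most likely to fail

Step 10 (hydrogenation of 15). The crowded tetrasubstituted diaryl double bond may not turn over. The acidic iridium hydrides may also trigger loss of silanol and aromatisation. The fallback sets out from 15 and gives up chemoselectivity. Heterogeneous hydrogenation over Pd(OH)2/C (H2, 4 bar, EtOAc/EtOH, neutral) is the usual way from 1,2-diaryl-3,4-dihydronaphthalenes to cis-1,2-diaryltetralins. It should saturate the alkene from the face opposite the silyl ether and at the same time cleave the five benzyl ethers. The product would be (1R,3S,4R)-4-(3,5-dihydroxyphenyl)-3-(4-hydroxyphenyl)-1-[(triisopropylsilyl)oxy]-1,2,3,4-tetrahydronaphthalene-5,7-diol F1. Exhaustive Williamson benzylation (BnBr, K2CO3, DMF) brings the material back to the route at 16.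

Step 16 (aryl addition and protonation). Facial selectivity in the proton transfer may be poor, or C1 may equilibrate to the more stable epimer while basic magnesium salts and excess reagent are still present during quench and work-up. The fallback sets out from 25. Instead of being quenched with acid, the enolate is silylated on oxygen (Me3SiCl, −78 → 0 °C) to {[(2S,3R)-4,6-bis(benzyloxy)-2-[4-(benzyloxy)phenyl]-3-[3,5-bis(benzyloxy)phenyl]-2,3-dihydro-1H-inden-1-ylidene][4-(benzyloxy)phenyl]methoxy}trimethylsilane F2. This compound can be freed of all salts. The proton is then delivered in a base-free medium by a Lewis acid assisted Brønsted acid: SnCl4 (10 mol %) with 2'-methoxy-[1,1'-binaphthalen]-2-ol (12 mol %) and 2,6-dimethylphenol as stoichiometric proton source, in toluene at −78 °C. The binaphthol enantiomer is chosen to reinforce the substrate bias. This known protonation of aryl-substituted silyl enol ethers comes back to the route at 26.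

Step 14 (Wolff contraction to the free ketene). The unprotected ketene must survive the whole irradiation. Secondary photolysis with loss of CO, dimerisation or traces of moisture may consume it before it is used. The fallback sets out from 21 and separates the photochemistry from the making of the ketene. The same contraction is run in THF/H2O at 0 °C, so each ketene molecule is hydrated as it forms. This gives the stable, purifiable (2R,3R)-4,6-bis(benzyloxy)-2-[4-(benzyloxy)phenyl]-3-[3,5-bis(benzyloxy)phenyl]-2,3-dihydro-1H-indene-1-carboxylic acid F3, whose C1 configuration is irrelevant. Oxalyl chloride with catalytic DMF converts it into (2R,3R)-4,6-bis(benzyloxy)-2-[4-(benzyloxy)phenyl]-3-[3,5-bis(benzyloxy)phenyl]-2,3-dihydro-1H-indene-1-carbonyl chloride F4. Dehydrochlorination with Et3N in toluene in the dark, the classical entry to aryl(alkyl)ketenes, then gives the ketene. After filtration of the ammonium salt under argon, the fallback rejoins the route at 22.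

Further compounds
F1 | step 10 | (1R,3S,4R)-4-(3,5-dihydroxyphenyl)-3-(4-hydroxyphenyl)-1-[(triisopropylsilyl)oxy]-1,2,3,4-tetrahydronaphthalene-5,7-diol | CC(C)[Si](C(C)C)(C(C)C)O[C@H]1c2cc(O)cc(O)c2[C@@H](c2cc(O)cc(O)c2)[C@@H](c2ccc(O)cc2)C1
F2 | step 16 | {[(2S,3R)-4,6-bis(benzyloxy)-2-[4-(benzyloxy)phenyl]-3-[3,5-bis(benzyloxy)phenyl]-2,3-dihydro-1H-inden-1-ylidene][4-(benzyloxy)phenyl]methoxy}trimethylsilane | C[Si](C)(C)OC(c1ccc(OCc2ccccc2)cc1)=C1c2cc(OCc3ccccc3)cc(OCc3ccccc3)c2[C@@H](c2cc(OCc3ccccc3)cc(OCc3ccccc3)c2)[C@H]1c1ccc(OCc2ccccc2)cc1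
F3 | step 14 | (2R,3R)-4,6-bis(benzyloxy)-2-[4-(benzyloxy)phenyl]-3-[3,5-bis(benzyloxy)phenyl]-2,3-dihydro-1H-indene-1-carboxylic acid (C1 epimers) | OC(=O)C1c2cc(OCc3ccccc3)cc(OCc3ccccc3)c2[C@@H](c2cc(OCc3ccccc3)cc(OCc3ccccc3)c2)[C@H]1c1ccc(OCc2ccccc2)cc1
F4 | step 14 | (2R,3R)-4,6-bis(benzyloxy)-2-[4-(benzyloxy)phenyl]-3-[3,5-bis(benzyloxy)phenyl]-2,3-dihydro-1H-indene-1-carbonyl chloride (C1 epimers) | ClC(=O)C1c2cc(OCc3ccccc3)cc(OCc3ccccc3)c2[C@@H](c2cc(OCc3ccccc3)cc(OCc3ccccc3)c2)[C@H]1c1ccc(OCc2ccccc2)cc1
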